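## Structural features

The target (39) is a germacrane-type sesquiterpenoid: a ten-membered carbocycle C1–C10, trans-fused along C6–C7 to an α-methylene γ-butyrolactone (O–C6, C7, C11, C12, with C13 as the exocyclic methylene). The carbocycle holds one trisubstituted alkene, C1=C10, whose C10 carries the C14 methyl ester; it is E (C2 trans to C14), so both ring bonds lie on the same side and the alkene is cis within the ring. Three contiguous stereocentres sit at C6 (R, lactone oxygen), C7 (S, ring fusion) and C8 (R, (2R)-2-methylbutanoyloxy). A fourth, isolated centre at C4 (R) carries the C15 hydroxymethyl group, separated from C6 only by the C5 methylene. The fragile parts are the methylene lactone (a Michael acceptor that tolerates neither carbanions, amines nor hydrides), the C8 oxygen (a free hydroxyl there can translactonise onto C12 or lactonise onto C14), the epimerisable α-centre of the side-chain ester, and the enoate. The real difficulty is the medium ring together with the C6–C7–C8 triad next to a remote centre, C4, that no neighbouring group can relay. The plan uses the fact that C6 and C8 are carbinol carbons of the same configuration on either side of C7. While the C5–C6 and C8–C9 arms are identical, C7 is not a stereocentre and C5–C9 is D-arabinitol with its central oxygen exchanged for the C11–C12 acetic acid unit. Closing the lactone ring (O6–C12) on one of the two diastereotopic hydroxyls then creates C7 and tells C5 from C9 in one event.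

## Logic of the disconnections

**39 to 35.** The last bonds cut are O–Si at C15 (39 from 38) and the C11=C13 double bond, traced through 37 and 36 to the C13–O benzyl ether of 35. The methylene lactone cannot coexist with the phosphonate carbanions that build C9–C10 and C1=C10, and enolising the lactone at the end would compete with the enoate and the side-chain ester. The end game therefore contains no C–C bond formation. The demand is that the C13 oxygen survives from 25 to 35, comes off without hydrogenation, and eliminates only towards C11.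

**35 to 31.** The C1=C10 bond is cut, giving the open-chain aldehyde phosphonate 34, which comes from 33 and 31 by adjusting the oxidation level at C1. This is the one ring bond whose formation creates no stereocentre, and the E-enoate that the olefination prefers is the ring-cis isomer required. All earlier intermediates become acyclic apart from the lactone. The forward step needs high dilution and a substrate without free hydroxyls or other carbanion acceptors.

**31 to 29 and 30.** The C9–C10 bond is cut; 30 delivers C10, C14 and the phosphonate in one piece. The forward step is an SN2 reaction on a β-acyloxy primary iodide. The C8 ester must already be in place, so that a free C8 hydroxyl never sits γ to the C14 ester.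

**29 to 25.** The C8–O acyl bond (29 from 27 and 28), the C9–I bond (27 from 26) and the ketal (26 from 25) are cut in turn. The side chain arrives with its stereocentre from 28, and C9 is told from C8 simply as primary against secondary.

**25 to 22 and 23.** The C11–C13 bond is cut. It is made at the last point where the lactone is the only enolisable group, which demands a kinetic lactone enolate and an electrophile reactive at −78 °C.

**22 to 17 and 18.** After removal of the silyl group (22 from 21) and return of C15 to the acyl level (21 from 20), the C3–C4 bond is cut. C4 is set by auxiliary-controlled alkylation. The more obvious cut at C4–C5 (a C5 halide plus a chiral enolate) is avoided: an unactivated, β-oxygenated iodide needs an amide enolate, which would deprotonate or attack the lactone. Instead C5 is first extended to the C5–C4–C15 acyl chain, and the imide, far more acidic than the lactone, is enolised. 18 brings C1–C3 with C1 masked as a terminal alkene. The forward steps need an activated electrophile and a chemoselective reduction of the imide beside the lactone.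

**17 to 10.** The C15–N bond (17 from 14 and 15) and the C4–C5 bond, as an alkene (13 from 10 and 11), are cut. A neutral stabilised ylide is used, so the aldehyde 12 is never exposed to base.

**10 to 7.** The C8,C9 ketal is removed (10 from 9), then the O6–C12 lactone bond and the two ketals of 7 are restored on paper. This is the strategic cut: it erases the C7 stereocentre and gives a precursor with two identical arms. The forward step must choose the hydroxyl that gives the trans lactone, by equilibration.

**7 to 4 and 5.** The C7–C11 bond is cut as an alkene (7 from 6, 6 from 4 and 5). A ketone olefination followed by hydrogenation needs no stereocontrol, because C7 carries two identical arms.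

**4 to 1 and 2.** The C7 carbonyl returns to the central carbinol (4 from 3), and the two terminal ketals are cut (3 from 1 and 2). Both oxygenated stereocentres come from the chiral pool. The forward step needs ketal formation at the terminal diols only.

## Other disconnections considered

**Alternative 1:** The cut is at C6–C7 together with the C8–O bond. In the forward sense the open-chain (E)-aldoxime A2 would be oxidised with bleach to its nitrile oxide, which adds across the (E)-C7=C8 alkene in the bridged mode to give the isoxazoline-bridged carbocycle A1.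
- In its favour: the ten-membered ring and the C7/C8 relationship arise in one stereospecific step from an acyclic precursor whose only stereocentre is C4, and the acetate arm is already on C7.
- Against it here: C6 emerges as C=N, so after N–O cleavage a β-hydroxy ketone must be reduced at C6 on the medium ring with no element to control the face, and it is prone to retro-aldol cleavage or dehydration. The absolute sense of addition rests on 1,4-induction from C4 through a flexible tether. The conjugated C1=C10 alkene of A2 is an activated dipolarophile within reach of a six-membered closure (C6 to C1), so chemoselectivity is not secured.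
- Comparison: on ring construction this plan is the better one (ring plus two centres in one step, against a separate macro-olefination). On stereocontrol the chosen plan is stronger, since C6 and C8 come from the pool and C7 from an equilibrium. Step economy is about equal, because A2 needs the same auxiliary chemistry for C4 and A1 needs several redox steps before the lactone exists.

**Alternative 2:** The cut is at C8–C9 with reconnection of C1–C6. In the forward sense the potassium alkoxide of the cis-1,2-dialkenylcyclohexanol A4 would undergo a chair anionic oxy-Cope shift to the ten-membered enolate, and hence the ketone A3.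
- In its favour: ring expansion avoids the entropic cost of closing a medium ring. The chair transition state should translate the cis arrangement into the ring-cis C1=C10 alkene and the enol ether geometry into C8. The enolate is formed regiospecifically at C6–C7 and could be alkylated there.
- Against it here: A3 lacks C11–C13. C6 and C7 would have to be set on the flexible ring by conformational control alone. C14 and the C8 oxygen arrive at the wrong oxidation or protection level. A4 itself needs three stereocentres and a defined enol ether.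
- Comparison: on ring formation this plan is better than the chosen one (no high-dilution step). On C4 the two are equal, since both need an external source of chirality. On the C6–C8 triad and on step count after the key step the chosen plan is ahead, because two of the three centres come from the pool.

**Alternative 3:** The cuts are at C7–C8 and C11–C13. In the forward sense the lithiated dithiane A7 would add to the butenolide A6 anti to its C5 arm, and the lactone enolate would be trapped by the iminium salt A8 to give the trans,trans lactone A5.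
- In its favour: conjugate addition with enolate trapping on γ-substituted butenolides is well-behaved chemistry; C6 comes from the pool and C7 and C11 follow by substrate control. The aminomethyl group is a ready precursor of the methylene. On this point the alternative is better than the chosen plan, which spends one step on the benzyloxymethyl handle and two on converting it.
- Against it here: C8 arrives as a dithiane at the ketone level and would need unmasking and a stereoselective reduction, so C8 is not secured. The tertiary amine is at risk with the alkyl iodides needed later. C10 arrives as a 1,1-disubstituted alkene with C14 as an ether, so the ring would have to be closed at C1–C2 or by metathesis to a trisubstituted alkene, and C14 oxidised afterwards.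
- Comparison: equal on C6 and on the C4–C5 problem (C5 still needs the same extension beside a lactone); better on C11–C13; weaker on C8 and on the ring closure.

Key step: step 5

Assumption: stereocentres that exist only in intermediates are drawn in the expected sense (C11 of 25 and 35–37, substituent trans to the C7 arm) or left open (C10 of 31–34, both epimers); both become sp2 later. TBDPS = tert-butyl(diphenyl)silyl; carbon locants in the prose follow the target numbering.

## Route

Step 1
Reactants: 1 D-arabinitol; 2 2,2-dimethoxypropane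
Product: 3 1,2:4,5-di-O-isopropylidene-D-arabinitol
Conditions: 2 (2.2 equiv), TsOH (cat.), DMF, 0 °C → rt; Et3N quench
Reagents that add atoms: none
Why: Acid-catalysed ketal exchange under kinetic control favours the two terminal dioxolanes over ketals that engage the central hydroxyl; no stereocentre is touched and the regioisomeric diacetonide should be separable by chromatography.

Step 2
Reactants: 3 1,2:4,5-di-O-isopropylidene-D-arabinitol
Product: 4 bis[(4R)-2,2-dimethyl-1,3-dioxolan-4-yl]methanone
Conditions: Dess–Martin periodinane, CH2Cl2, rt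
Reagents that add atoms: none
Why: Dess–Martin oxidation of the secondary alcohol under non-basic conditions should give the C2-symmetric ketone without epimerising the two α-alkoxy centres.

Step 3
Reactants: 4 bis[(4R)-2,2-dimethyl-1,3-dioxolan-4-yl]methanone; 5 triethyl phosphonoacetate
Product: 6 ethyl 3,3-bis[(4S)-2,2-dimethyl-1,3-dioxolan-4-yl]prop-2-enoate
Conditions: 5 (1.2 equiv), NaH (1.1 equiv), THF, 0 °C; then 4, 0 °C → rt
Reagents that add atoms: none
Why: Horner–Wadsworth–Emmons olefination of an α,α'-dialkoxy ketone, which is activated towards addition; the phosphonate is kept in excess over NaH so that no free base enolises the ketone, and the alkene is not a stereogenic unit because its two β-substituents are identical.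

Step 4
Reactants: 6 ethyl 3,3-bis[(4S)-2,2-dimethyl-1,3-dioxolan-4-yl]prop-2-enoate
Product: 7 ethyl 3,3-bis[(4S)-2,2-dimethyl-1,3-dioxolan-4-yl]propanoate
Conditions: H2 (1–3 atm), 10% Pd/C, EtOAc, rt
Reagents that add atoms: none
Why: Heterogeneous catalytic hydrogenation of the conjugated alkene; C7 receives hydrogen but carries two identical arms of the same configuration, so no stereocentre arises and facial selectivity does not matter.

Step 5
Reactants: 7 ethyl 3,3-bis[(4S)-2,2-dimethyl-1,3-dioxolan-4-yl]propanoate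
Product: 9 (4R,5S)-4-[(1S)-1,2-dihydroxyethyl]-5-(hydroxymethyl)oxolan-2-one, via pentaol ester 8 (not isolated)
Conditions: 1 M aq. HCl–THF (1:1), 45 °C; evaporate (PhMe azeotrope); then CSA (cat.), MeCN–THF, 50 °C, to equilibrium
Reagents that add atoms: none
Why: Acid-catalysed ketal hydrolysis through the dioxolanyl oxocarbenium ions frees both arms to give 8, and acid-catalysed acyl substitution at C12 by a γ-hydroxyl (tetrahedral intermediate, loss of ethanol) closes the lactone. The closest known reaction type is the one-pot ketal cleavage and γ-lactonisation of hydroxy esters on sugar-alcohol scaffolds. The one ring formed is the γ-lactone, closed in the 5-exo-trig mode by O6 on the C12 carbonyl. The one new stereocentre is C7: it becomes stereogenic only when one of its two identical arms is tied into the ring, and its configuration is set by the fixed, like configurations of C6 and C8 through the preference for the trans-4,5-disubstituted lactone. The step needs selectivity between the two diastereotopic secondary hydroxyls (trans against cis γ-lactone) and against the primary hydroxyls (δ-lactones). Both are thermodynamic: under the anhydrous acid of the second stage all lactones interconvert by reversible translactonisation, five-membered lactones are favoured over six-membered ones, and the cis isomer must hold the C5 hydroxymethyl group and the C8 side chain eclipsed. Evaporation removes water and ethanol, which moves open forms to lactone. The size of the trans preference is the uncertain point, so the equilibration is continued in step 6, where the C8 arm becomes a bulkier dioxolane.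

Step 6
Reactants: 9 (4R,5S)-4-[(1S)-1,2-dihydroxyethyl]-5-(hydroxymethyl)oxolan-2-one; 2 2,2-dimethoxypropane
Product: 10 (4R,5S)-4-[(4S)-2,2-dimethyl-1,3-dioxolan-4-yl]-5-(hydroxymethyl)oxolan-2-one
Conditions: 2, TsOH (cat.), acetone, rt; Et3N quench
Reagents that add atoms: none
Why: Acid-catalysed acetonide formation takes the vicinal C8,C9-diol (five-membered dioxolane) and leaves the isolated primary C5 hydroxyl free; translactonisation stays possible until the C8 hydroxyl is tied up, which should favour the trans lactone further, and any cis isomer should be separable at this stage.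

Step 7
Reactants: 10 (4R,5S)-4-[(4S)-2,2-dimethyl-1,3-dioxolan-4-yl]-5-(hydroxymethyl)oxolan-2-one; 11 benzyl (triphenylphosphoranylidene)acetate
Product: 13 benzyl (2E)-3-[(2R,3S)-3-[(4S)-2,2-dimethyl-1,3-dioxolan-4-yl]-5-oxooxolan-2-yl]prop-2-enoate, via aldehyde 12 (not isolated)
Conditions: Dess–Martin periodinane, CH2Cl2, 0 °C → rt; then 11, rt
Reagents that add atoms: none
Why: Dess–Martin oxidation gives the α-acyloxy aldehyde, which is trapped in the same flask by the neutral stabilised ylide (Wittig reaction) before it can epimerise at C6; the alkene geometry does not matter because the bond is saturated next.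

Step 8
Reactants: 13 benzyl (2E)-3-[(2R,3S)-3-[(4S)-2,2-dimethyl-1,3-dioxolan-4-yl]-5-oxooxolan-2-yl]prop-2-enoate
Product: 14 3-[(2R,3S)-3-[(4S)-2,2-dimethyl-1,3-dioxolan-4-yl]-5-oxooxolan-2-yl]propanoic acid
Conditions: H2 (1 atm), 10% Pd/C, EtOAc, rt
Reagents that add atoms: none
Why: Catalytic hydrogenation saturates C4=C5 and hydrogenolyses the benzyl ester in one operation; the electron-poor alkene is reduced quickly at 1 atm, which should keep hydrogenolysis of the allylic lactone C6–O bond to a minimum.

Step 9
Reactants: 14 3-[(2R,3S)-3-[(4S)-2,2-dimethyl-1,3-dioxolan-4-yl]-5-oxooxolan-2-yl]propanoic acid; 15 (4R)-4-benzyl-1,3-oxazolidin-2-one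
Product: 17 (4R)-4-benzyl-3-{3-[(2R,3S)-3-[(4S)-2,2-dimethyl-1,3-dioxolan-4-yl]-5-oxooxolan-2-yl]propanoyl}-1,3-oxazolidin-2-one, via mixed pivalic anhydride 16 (not isolated)
Conditions: t-BuCOCl, Et3N, THF, −20 °C; then 15, LiCl, −20 °C → rt
Reagents that add atoms: none
Why: Mixed-anhydride activation followed by LiCl/Et3N-mediated N-acylation of the oxazolidinone uses no strong base, so the lactone and the ketal stay intact.

Step 10
Reactants: 17 (4R)-4-benzyl-3-{3-[(2R,3S)-3-[(4S)-2,2-dimethyl-1,3-dioxolan-4-yl]-5-oxooxolan-2-yl]propanoyl}-1,3-oxazolidin-2-one; 18 allyl iodide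
Product: 20 (4R)-4-benzyl-3-[(2R)-2-{[(2R,3S)-3-[(4S)-2,2-dimethyl-1,3-dioxolan-4-yl]-5-oxooxolan-2-yl]methyl}pent-4-enoyl]-1,3-oxazolidin-2-one, via sodium enolate 19 (not isolated)
Conditions: NaN(SiMe3)2 (1.05 equiv), THF, −78 °C; 18, −78 → −45 °C
Reagents that add atoms: none
Why: Evans asymmetric alkylation: the imide, far more acidic than the lactone, is deprotonated selectively to the chelated Z-enolate, and allyl iodide attacks the face opposite the benzyl group of the (R)-auxiliary, which sets C4 as R; the weakly basic imide enolate should leave the lactone alone at −78 °C.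

Step 11
Reactants: 20 (4R)-4-benzyl-3-[(2R)-2-{[(2R,3S)-3-[(4S)-2,2-dimethyl-1,3-dioxolan-4-yl]-5-oxooxolan-2-yl]methyl}pent-4-enoyl]-1,3-oxazolidin-2-one
Product: 21 (4S,5R)-4-[(4S)-2,2-dimethyl-1,3-dioxolan-4-yl]-5-[(2R)-2-(hydroxymethyl)pent-4-en-1-yl]oxolan-2-one
Conditions: NaBH4, THF–H2O (4:1), 0 °C → rt
Reagents that add atoms: none
Why: Reductive cleavage of the N-acyl oxazolidinone: borohydride attacks the activated exocyclic imide carbonyl much faster than the lactone, which should give the C15 alcohol and return the auxiliary.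

Step 12
Reactants: 21 (4S,5R)-4-[(4S)-2,2-dimethyl-1,3-dioxolan-4-yl]-5-[(2R)-2-(hydroxymethyl)pent-4-en-1-yl]oxolan-2-one
Product: 22 (4S,5R)-5-[(2R)-2-(TBDPS-oxymethyl)pent-4-en-1-yl]-4-[(4S)-2,2-dimethyl-1,3-dioxolan-4-yl]oxolan-2-one
Conditions: TBDPSCl, imidazole, CH2Cl2, rt
Reagents that add atoms: tert-butyl(chloro)diphenylsilane, CC(C)(C)[Si](Cl)(c1ccccc1)c1ccccc1
Why: Silyl ether protection of the primary alcohol masks C15 through the enolate, acylation and olefination steps ahead.

Step 13
Reactants: 22 (4S,5R)-5-[(2R)-2-(TBDPS-oxymethyl)pent-4-en-1-yl]-4-[(4S)-2,2-dimethyl-1,3-dioxolan-4-yl]oxolan-2-one; 23 benzyl chloromethyl ether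
Product: 25 (3R,4S,5R)-3-[(benzyloxy)methyl]-5-[(2R)-2-(TBDPS-oxymethyl)pent-4-en-1-yl]-4-[(4S)-2,2-dimethyl-1,3-dioxolan-4-yl]oxolan-2-one, via lithium enolate 24 (not isolated)
Conditions: LiN(iPr)2, THF, −78 °C; 23, DMPU, −78 → −40 °C
Reagents that add atoms: none
Why: Kinetic lactone enolate alkylation with a reactive α-chloro ether; the electrophile should enter anti to the C7 substituent, and the benzyloxymethyl group is a base-stable precursor of the C13 methylene, installed while the lactone is the only enolisable group.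

Step 14
Reactants: 25 (3R,4S,5R)-3-[(benzyloxy)methyl]-5-[(2R)-2-(TBDPS-oxymethyl)pent-4-en-1-yl]-4-[(4S)-2,2-dimethyl-1,3-dioxolan-4-yl]oxolan-2-one
Product: 26 (3R,4R,5R)-3-[(benzyloxy)methyl]-5-[(2R)-2-(TBDPS-oxymethyl)pent-4-en-1-yl]-4-[(1S)-1,2-dihydroxyethyl]oxolan-2-one
Conditions: AcOH–H2O (4:1), 40 °C
Reagents that add atoms: none
Why: Acid hydrolysis of the acetonide; the silyl and benzyl ethers survive, and the trans 12,6-lactone remains the preferred γ-lactone for the same reason as in step 5.

Step 15
Reactants: 26 (3R,4R,5R)-3-[(benzyloxy)methyl]-5-[(2R)-2-(TBDPS-oxymethyl)pent-4-en-1-yl]-4-[(1S)-1,2-dihydroxyethyl]oxolan-2-one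
Product: 27 (3R,4R,5R)-3-[(benzyloxy)methyl]-5-[(2R)-2-(TBDPS-oxymethyl)pent-4-en-1-yl]-4-[(1S)-1-hydroxy-2-iodoethyl]oxolan-2-one
Conditions: I2, PPh3, imidazole (1.1 equiv each), THF, 0 °C
Reagents that add atoms: iodine, II
Why: Appel-type iodination through the alkoxyphosphonium ion is much faster at the primary C9 hydroxyl than at the hindered secondary C8 hydroxyl; low temperature and near-stoichiometric reagent avoid deoxygenation of the diol.

Step 16
Reactants: 27 (3R,4R,5R)-3-[(benzyloxy)methyl]-5-[(2R)-2-(TBDPS-oxymethyl)pent-4-en-1-yl]-4-[(1S)-1-hydroxy-2-iodoethyl]oxolan-2-one; 28 (2R)-2-methylbutanoic acid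
Product: 29 (1S)-1-[(2R,3S,4R)-4-[(benzyloxy)methyl]-2-[(2R)-2-(TBDPS-oxymethyl)pent-4-en-1-yl]-5-oxooxolan-3-yl]-2-iodoethyl (2R)-2-methylbutanoate
Conditions: 28, DCC, DMAP (cat.), CH2Cl2, 0 °C → rt
Reagents that add atoms: none
Why: Steglich esterification puts the side chain on C8 before C14 exists, so that a free C8 hydroxyl never faces the C14 ester; low temperature and catalytic DMAP limit epimerisation of the acid α-centre.

Step 17
Reactants: 29 (1S)-1-[(2R,3S,4R)-4-[(benzyloxy)methyl]-2-[(2R)-2-(TBDPS-oxymethyl)pent-4-en-1-yl]-5-oxooxolan-3-yl]-2-iodoethyl (2R)-2-methylbutanoate; 30 trimethyl phosphonoacetate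
Product: 31 methyl (4R)-4-[(2R,3S,4R)-4-[(benzyloxy)methyl]-2-[(2R)-2-(TBDPS-oxymethyl)pent-4-en-1-yl]-5-oxooxolan-3-yl]-2-(dimethoxyphosphoryl)-4-{[(2R)-2-methylbutanoyl]oxy}butanoate (C10 epimers)
Conditions: 30 (3 equiv), NaH (2.5 equiv), DMF, 0 °C; then 29, 50 °C
Reagents that add atoms: none
Why: SN2 C-alkylation of the stabilised phosphonoacetate anion in a dipolar aprotic solvent forms C9–C10; the anion is too weakly basic to enolise the lactone or the side-chain ester, and the new C10 centre is formed as a mixture that becomes sp2 in step 20.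

Step 18
Reactants: 31 methyl (4R)-4-[(2R,3S,4R)-4-[(benzyloxy)methyl]-2-[(2R)-2-(TBDPS-oxymethyl)pent-4-en-1-yl]-5-oxooxolan-3-yl]-2-(dimethoxyphosphoryl)-4-{[(2R)-2-methylbutanoyl]oxy}butanoate
Product: 33 methyl (4R)-4-[(2R,3S,4R)-4-[(benzyloxy)methyl]-2-[(2R)-5-hydroxy-2-(TBDPS-oxymethyl)pentyl]-5-oxooxolan-3-yl]-2-(dimethoxyphosphoryl)-4-{[(2R)-2-methylbutanoyl]oxy}butanoate, via alkylborane 32 (not isolated)
Conditions: 9-BBN, THF, 0 °C → rt; then 30% H2O2, aq. NaOAc, 0 °C
Reagents that add atoms: hydrogen peroxide, OO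
Why: Hydroboration–oxidation: 9-BBN adds anti-Markovnikov to the terminal alkene only and leaves the esters, lactone and phosphonate untouched; the acetate-buffered peroxide oxidation avoids ester hydrolysis.

Step 19
Reactants: 33 methyl (4R)-4-[(2R,3S,4R)-4-[(benzyloxy)methyl]-2-[(2R)-5-hydroxy-2-(TBDPS-oxymethyl)pentyl]-5-oxooxolan-3-yl]-2-(dimethoxyphosphoryl)-4-{[(2R)-2-methylbutanoyl]oxy}butanoate
Product: 34 methyl (4R)-4-[(2R,3S,4R)-4-[(benzyloxy)methyl]-2-[(2R)-5-oxo-2-(TBDPS-oxymethyl)pentyl]-5-oxooxolan-3-yl]-2-(dimethoxyphosphoryl)-4-{[(2R)-2-methylbutanoyl]oxy}butanoate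
Conditions: Dess–Martin periodinane, CH2Cl2, rt
Reagents that add atoms: none
Why: Dess–Martin oxidation gives the C1 aldehyde without base, so no olefination starts before dilution.

Step 20
Reactants: 34 methyl (4R)-4-[(2R,3S,4R)-4-[(benzyloxy)methyl]-2-[(2R)-5-oxo-2-(TBDPS-oxymethyl)pentyl]-5-oxooxolan-3-yl]-2-(dimethoxyphosphoryl)-4-{[(2R)-2-methylbutanoyl]oxy}butanoate
Product: 35 methyl (3R,3aS,4R,6E,10R,11aR)-3-[(benzyloxy)methyl]-10-(TBDPS-oxymethyl)-4-{[(2R)-2-methylbutanoyl]oxy}-2-oxo-2,3,3a,4,5,8,9,10,11,11a-decahydrocyclodeca[b]furan-6-carboxylate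
Conditions: LiCl, DBU, MeCN, 1 mM (slow addition of 34), rt
Reagents that add atoms: none
Why: Intramolecular Horner–Wadsworth–Emmons olefination under Masamune–Roush conditions at high dilution closes the ten-membered ring at C1=C10; α-alkyl phosphonoacetates favour the E-enoate (C14 trans to C2), which is also the ring-cis and less strained geometry, and the trans-disubstituted lactone removes two rotors from the chain.

Step 21
Reactants: 35 methyl (3R,3aS,4R,6E,10R,11aR)-3-[(benzyloxy)methyl]-10-(TBDPS-oxymethyl)-4-{[(2R)-2-methylbutanoyl]oxy}-2-oxo-2,3,3a,4,5,8,9,10,11,11a-decahydrocyclodeca[b]furan-6-carboxylate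
Product: 36 methyl (3R,3aS,4R,6E,10R,11aR)-3-(hydroxymethyl)-10-(TBDPS-oxymethyl)-4-{[(2R)-2-methylbutanoyl]oxy}-2-oxo-2,3,3a,4,5,8,9,10,11,11a-decahydrocyclodeca[b]furan-6-carboxylate
Conditions: BCl3, C6HMe5, CH2Cl2, −78 °C; then MeOH–H2O
Reagents that add atoms: none
Why: Lewis-acid debenzylation with pentamethylbenzene as a non-nucleophilic trap for the benzyl cation (Friedel–Crafts capture) at −78 °C should spare the enoate, both esters, the lactone and the silyl ether; hydrogenolysis is ruled out by the alkene.

Step 22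
Reactants: 36 methyl (3R,3aS,4R,6E,10R,11aR)-3-(hydroxymethyl)-10-(TBDPS-oxymethyl)-4-{[(2R)-2-methylbutanoyl]oxy}-2-oxo-2,3,3a,4,5,8,9,10,11,11a-decahydrocyclodeca[b]furan-6-carboxylate
Product: 38 methyl (3aS,4R,6E,10R,11aR)-10-(TBDPS-oxymethyl)-3-methylidene-4-{[(2R)-2-methylbutanoyl]oxy}-2-oxo-2,3,3a,4,5,8,9,10,11,11a-decahydrocyclodeca[b]furan-6-carboxylate, via mesylate 37 (not isolated)
Conditions: MsCl, Et3N, CH2Cl2, 0 °C; then DBU, 0 °C → rt
Reagents that add atoms: none
Why: Mesylation followed by E1cB elimination; the only hydrogen β to the leaving group is the acidic one at C11, so the double bond can form only as the exocyclic C11=C13 methylene.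

Step 23
Reactants: 38 methyl (3aS,4R,6E,10R,11aR)-10-(TBDPS-oxymethyl)-3-methylidene-4-{[(2R)-2-methylbutanoyl]oxy}-2-oxo-2,3,3a,4,5,8,9,10,11,11a-decahydrocyclodeca[b]furan-6-carboxylate
Product: 39 methyl (3aS,4R,6E,10R,11aR)-10-(hydroxymethyl)-3-methylidene-4-{[(2R)-2-methylbutanoyl]oxy}-2-oxo-2,3,3a,4,5,8,9,10,11,11a-decahydrocyclodeca[b]furan-6-carboxylate
Conditions: HF·pyridine, THF–pyridine, 0 °C → rt
Reagents that add atoms: none
Why: Fluoride-mediated desilylation in a buffered, weakly acidic medium should free the C15 hydroxyl without conjugate addition to the methylene lactone, acyl migration or translactonisation.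

## Compound list

1 | D-arabinitol | OC[C@@H](O)C(O)[C@H](O)CO | starting material
2 | 2,2-dimethoxypropane | COC(C)(C)OC | starting material
3 | 1,2:4,5-di-O-isopropylidene-D-arabinitol | OC([C@H]1COC(C)(C)O1)[C@H]1COC(C)(C)O1 | intermediate
4 | bis[(4R)-2,2-dimethyl-1,3-dioxolan-4-yl]methanone | O=C([C@H]1COC(C)(C)O1)[C@H]1COC(C)(C)O1 | intermediate
5 | triethyl phosphonoacetate | CCOC(=O)CP(=O)(OCC)OCC | starting material
6 | ethyl 3,3-bis[(4S)-2,2-dimethyl-1,3-dioxolan-4-yl]prop-2-enoate | CCOC(=O)C=C([C@H]1COC(C)(C)O1)[C@H]1COC(C)(C)O1 | intermediate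
7 | ethyl 3,3-bis[(4S)-2,2-dimethyl-1,3-dioxolan-4-yl]propanoate | CCOC(=O)CC([C@H]1COC(C)(C)O1)[C@H]1COC(C)(C)O1 | intermediate
8 | ethyl (4S)-3-[(1S)-1,2-dihydroxyethyl]-4,5-dihydroxypentanoate (pentaol ester, not isolated) | CCOC(=O)CC([C@H](O)CO)[C@H](O)CO | intermediate
9 | (4R,5S)-4-[(1S)-1,2-dihydroxyethyl]-5-(hydroxymethyl)oxolan-2-one | O=C1C[C@H]([C@H](O)CO)[C@@H](CO)O1 | intermediate
10 | (4R,5S)-4-[(4S)-2,2-dimethyl-1,3-dioxolan-4-yl]-5-(hydroxymethyl)oxolan-2-one | O=C1C[C@H]([C@H]2COC(C)(C)O2)[C@@H](CO)O1 | intermediate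
11 | benzyl (triphenylphosphoranylidene)acetate | O=C(C=P(c1ccccc1)(c1ccccc1)c1ccccc1)OCc1ccccc1 | starting material
12 | (2S,3R)-3-[(4S)-2,2-dimethyl-1,3-dioxolan-4-yl]-5-oxooxolane-2-carbaldehyde (not isolated) | O=C1C[C@H]([C@H]2COC(C)(C)O2)[C@@H](C=O)O1 | intermediate
13 | benzyl (2E)-3-[(2R,3S)-3-[(4S)-2,2-dimethyl-1,3-dioxolan-4-yl]-5-oxooxolan-2-yl]prop-2-enoate | O=C1C[C@H]([C@H]2COC(C)(C)O2)[C@@H](/C=C/C(=O)OCc2ccccc2)O1 | intermediate
14 | 3-[(2R,3S)-3-[(4S)-2,2-dimethyl-1,3-dioxolan-4-yl]-5-oxooxolan-2-yl]propanoic acid | O=C1C[C@H]([C@H]2COC(C)(C)O2)[C@@H](CCC(=O)O)O1 | intermediate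
15 | (4R)-4-benzyl-1,3-oxazolidin-2-one | O=C1N[C@H](Cc2ccccc2)CO1 | starting material
16 | mixed pivalic anhydride of 14 (not isolated) | O=C1C[C@H]([C@H]2COC(C)(C)O2)[C@@H](CCC(=O)OC(=O)C(C)(C)C)O1 | intermediate
17 | (4R)-4-benzyl-3-{3-[(2R,3S)-3-[(4S)-2,2-dimethyl-1,3-dioxolan-4-yl]-5-oxooxolan-2-yl]propanoyl}-1,3-oxazolidin-2-one | O=C1C[C@H]([C@H]2COC(C)(C)O2)[C@@H](CCC(=O)N2[C@H](Cc3ccccc3)COC2=O)O1 | intermediate
18 | allyl iodide (3-iodoprop-1-ene) | C=CCI | starting material
19 | sodium (Z)-enolate of 17 (not isolated) | O=C1C[C@H]([C@H]2COC(C)(C)O2)[C@@H](C/C=C(\[O-])N2[C@H](Cc3ccccc3)COC2=O)O1.[Na+] | intermediate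
20 | (4R)-4-benzyl-3-[(2R)-2-{[(2R,3S)-3-[(4S)-2,2-dimethyl-1,3-dioxolan-4-yl]-5-oxooxolan-2-yl]methyl}pent-4-enoyl]-1,3-oxazolidin-2-one | O=C1C[C@H]([C@H]2COC(C)(C)O2)[C@@H](C[C@@H](CC=C)C(=O)N2[C@H](Cc3ccccc3)COC2=O)O1 | intermediate
21 | (4S,5R)-4-[(4S)-2,2-dimethyl-1,3-dioxolan-4-yl]-5-[(2R)-2-(hydroxymethyl)pent-4-en-1-yl]oxolan-2-one | O=C1C[C@H]([C@H]2COC(C)(C)O2)[C@@H](C[C@@H](CC=C)CO)O1 | intermediate
22 | (4S,5R)-5-[(2R)-2-(TBDPS-oxymethyl)pent-4-en-1-yl]-4-[(4S)-2,2-dimethyl-1,3-dioxolan-4-yl]oxolan-2-one | O=C1C[C@H]([C@H]2COC(C)(C)O2)[C@@H](C[C@@H](CC=C)CO[Si](c2ccccc2)(c2ccccc2)C(C)(C)C)O1 | intermediate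
23 | benzyl chloromethyl ether | ClCOCc1ccccc1 | starting material
24 | lithium enolate of 22 (not isolated) | [Li+].[O-]C1=C[C@H]([C@H]2COC(C)(C)O2)[C@@H](C[C@@H](CC=C)CO[Si](c2ccccc2)(c2ccccc2)C(C)(C)C)O1 | intermediate
25 | (3R,4S,5R)-3-[(benzyloxy)methyl]-5-[(2R)-2-(TBDPS-oxymethyl)pent-4-en-1-yl]-4-[(4S)-2,2-dimethyl-1,3-dioxolan-4-yl]oxolan-2-one | O=C1[C@@H](COCc2ccccc2)[C@H]([C@H]2COC(C)(C)O2)[C@@H](C[C@@H](CC=C)CO[Si](c2ccccc2)(c2ccccc2)C(C)(C)C)O1 | intermediate
26 | (3R,4R,5R)-3-[(benzyloxy)methyl]-5-[(2R)-2-(TBDPS-oxymethyl)pent-4-en-1-yl]-4-[(1S)-1,2-dihydroxyethyl]oxolan-2-one | O=C1[C@@H](COCc2ccccc2)[C@H]([C@H](O)CO)[C@@H](C[C@@H](CC=C)CO[Si](c2ccccc2)(c2ccccc2)C(C)(C)C)O1 | intermediate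
27 | (3R,4R,5R)-3-[(benzyloxy)methyl]-5-[(2R)-2-(TBDPS-oxymethyl)pent-4-en-1-yl]-4-[(1S)-1-hydroxy-2-iodoethyl]oxolan-2-one | O=C1[C@@H](COCc2ccccc2)[C@H]([C@H](O)CI)[C@@H](C[C@@H](CC=C)CO[Si](c2ccccc2)(c2ccccc2)C(C)(C)C)O1 | intermediate
28 | (2R)-2-methylbutanoic acid | CC[C@@H](C)C(O)=O | starting material
29 | (1S)-1-[(2R,3S,4R)-4-[(benzyloxy)methyl]-2-[(2R)-2-(TBDPS-oxymethyl)pent-4-en-1-yl]-5-oxooxolan-3-yl]-2-iodoethyl (2R)-2-methylbutanoate | O=C1[C@@H](COCc2ccccc2)[C@H]([C@H](OC(=O)[C@H](C)CC)CI)[C@@H](C[C@@H](CC=C)CO[Si](c2ccccc2)(c2ccccc2)C(C)(C)C)O1 | intermediate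
30 | trimethyl phosphonoacetate | COC(=O)CP(=O)(OC)OC | starting material
31 | methyl (4R)-4-[(2R,3S,4R)-4-[(benzyloxy)methyl]-2-[(2R)-2-(TBDPS-oxymethyl)pent-4-en-1-yl]-5-oxooxolan-3-yl]-2-(dimethoxyphosphoryl)-4-{[(2R)-2-methylbutanoyl]oxy}butanoate (C10 epimers) | O=C1[C@@H](COCc2ccccc2)[C@H]([C@H](OC(=O)[C@H](C)CC)CC(C(=O)OC)P(=O)(OC)OC)[C@@H](C[C@@H](CC=C)CO[Si](c2ccccc2)(c2ccccc2)C(C)(C)C)O1 | intermediate
32 | C1 9-borabicyclo[3.3.1]nonan-9-yl adduct of 31 (alkylborane, not isolated) | O=C1[C@@H](COCc2ccccc2)[C@H]([C@H](OC(=O)[C@H](C)CC)CC(C(=O)OC)P(=O)(OC)OC)[C@@H](C[C@@H](CCCB2C3CCCC2CCC3)CO[Si](c2ccccc2)(c2ccccc2)C(C)(C)C)O1 | intermediate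
33 | methyl (4R)-4-[(2R,3S,4R)-4-[(benzyloxy)methyl]-2-[(2R)-5-hydroxy-2-(TBDPS-oxymethyl)pentyl]-5-oxooxolan-3-yl]-2-(dimethoxyphosphoryl)-4-{[(2R)-2-methylbutanoyl]oxy}butanoate (C10 epimers) | O=C1[C@@H](COCc2ccccc2)[C@H]([C@H](OC(=O)[C@H](C)CC)CC(C(=O)OC)P(=O)(OC)OC)[C@@H](C[C@@H](CCCO)CO[Si](c2ccccc2)(c2ccccc2)C(C)(C)C)O1 | intermediate
34 | methyl (4R)-4-[(2R,3S,4R)-4-[(benzyloxy)methyl]-2-[(2R)-5-oxo-2-(TBDPS-oxymethyl)pentyl]-5-oxooxolan-3-yl]-2-(dimethoxyphosphoryl)-4-{[(2R)-2-methylbutanoyl]oxy}butanoate (C10 epimers) | O=C1[C@@H](COCc2ccccc2)[C@H]([C@H](OC(=O)[C@H](C)CC)CC(C(=O)OC)P(=O)(OC)OC)[C@@H](C[C@@H](CCC=O)CO[Si](c2ccccc2)(c2ccccc2)C(C)(C)C)O1 | intermediate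
35 | methyl (3R,3aS,4R,6E,10R,11aR)-3-[(benzyloxy)methyl]-10-(TBDPS-oxymethyl)-4-{[(2R)-2-methylbutanoyl]oxy}-2-oxo-2,3,3a,4,5,8,9,10,11,11a-decahydrocyclodeca[b]furan-6-carboxylate | C(OCc4ccccc4)[C@@H]1C(=O)O[C@@H]2C[C@H](CO[Si](c3ccccc3)(c3ccccc3)C(C)(C)C)CC/C=C(/C(=O)OC)C[C@@H](OC(=O)[C@H](C)CC)[C@@H]12 | intermediate
36 | methyl (3R,3aS,4R,6E,10R,11aR)-3-(hydroxymethyl)-10-(TBDPS-oxymethyl)-4-{[(2R)-2-methylbutanoyl]oxy}-2-oxo-2,3,3a,4,5,8,9,10,11,11a-decahydrocyclodeca[b]furan-6-carboxylate | OC[C@@H]1C(=O)O[C@@H]2C[C@H](CO[Si](c3ccccc3)(c3ccccc3)C(C)(C)C)CC/C=C(/C(=O)OC)C[C@@H](OC(=O)[C@H](C)CC)[C@@H]12 | intermediate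
37 | C13 methanesulfonate of 36 (not isolated) | CS(=O)(=O)OC[C@@H]1C(=O)O[C@@H]2C[C@H](CO[Si](c3ccccc3)(c3ccccc3)C(C)(C)C)CC/C=C(/C(=O)OC)C[C@@H](OC(=O)[C@H](C)CC)[C@@H]12 | intermediate
38 | methyl (3aS,4R,6E,10R,11aR)-10-(TBDPS-oxymethyl)-3-methylidene-4-{[(2R)-2-methylbutanoyl]oxy}-2-oxo-2,3,3a,4,5,8,9,10,11,11a-decahydrocyclodeca[b]furan-6-carboxylate | C=C1C(=O)O[C@@H]2C[C@H](CO[Si](c3ccccc3)(c3ccccc3)C(C)(C)C)CC/C=C(/C(=O)OC)C[C@@H](OC(=O)[C@H](C)CC)[C@@H]12 | intermediate
39 | methyl (3aS,4R,6E,10R,11aR)-10-(hydroxymethyl)-3-methylidene-4-{[(2R)-2-methylbutanoyl]oxy}-2-oxo-2,3,3a,4,5,8,9,10,11,11a-decahydrocyclodeca[b]furan-6-carboxylate (CNP0141952.3) | C=C1C(=O)O[C@@H]2C[C@H](CO)CC/C=C(/C(=O)OC)C[C@@H](OC(=O)[C@H](C)CC)[C@@H]12 | target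

## Step count and least certain steps

Total step count: 23. Longest linear sequence: 23 steps (1 to 39); every other reactant is commercial.

**Step 5 (key step).** What is most likely to go wrong is an insufficient thermodynamic bias between the two γ-lactones, or incomplete equilibration, so that lactonisation on the wrong diastereotopic hydroxyl persists. The energy gap between trans and cis 4,5-disubstituted lactones with small, hydrogen-bonding substituents may be modest. The fallback replaces thermodynamic by kinetic control; it sets out from 6 and returns at 10. Aqueous acid on 6 would cleave both ketals and lactonise whichever arm is cis to the ester, giving the butenolide (5S)-4-[(1S)-1,2-dihydroxyethyl]-5-(hydroxymethyl)furan-2(5H)-one F1; either arm gives the same compound because C7 is sp2. Acetonation of its diol with 2 would give (5S)-4-[(4S)-2,2-dimethyl-1,3-dioxolan-4-yl]-5-(hydroxymethyl)furan-2(5H)-one F2. Hydroxyl-directed hydrogenation with [Ir(cod)(PCy3)(py)]PF6 and H2 in CH2Cl2 would deliver hydrogen to C7 from the face of the C5 hydroxymethyl group and so give the trans lactone 10.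

**Step 20.** What is most likely to go wrong is intermolecular olefination (cyclic dimers and oligomers) outrunning ring closure, because the ten-membered transition state carries transannular strain; partial loss of E-selectivity is a second risk. The fallback closes the same bond by metathesis; it sets out from 34 and returns at 35. Non-basic Takai–Lombardo methylenation (Zn, CH2Br2, TiCl4) of the aldehyde would give the but-3-enyl phosphonate F9. Olefination of its phosphonate with aqueous formaldehyde and K2CO3 would give the 2-substituted acrylate F10. Ring-closing metathesis with the second-generation Hoveyda–Grubbs catalyst in toluene at 80 °C and 1 mM would then form C1=C10 with loss of ethene to give 35; the ring should again enforce the ring-cis alkene.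

**Step 17.** What is most likely to go wrong is slow substitution at the β-branched, β-acyloxy iodide, which would let E2 elimination towards the enol ester or acyl transfer compete. The fallback builds C9–C10 as an alkene and reduces it; it sets out from 26 and returns at 31. Selective silylation of the primary hydroxyl (Et3SiCl, imidazole, −20 °C) would give the C9 triethylsilyl ether F5, and Steglich esterification with 28 the C8 ester F6. Swern oxidation, which converts primary triethylsilyl ethers directly, would give the α-acyloxy aldehyde F7. Knoevenagel condensation with 30 (TiCl4, N-methylmorpholine, THF, 0 °C) would give the alkylidene phosphonoacetate F8 as an E/Z mixture, and conjugate reduction with NaBH4 in MeOH–THF at −20 °C would give 31.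

**Step 11.** What is most likely to go wrong is over-reduction, that is, hydride attack on the lactone carbonyl in competition with the imide. The fallback separates cleavage from reduction; it sets out from 20 and returns at 21. LiOH/H2O2 in THF–H2O at 0 °C would release the auxiliary and give the acid (2R)-2-{[(2R,3S)-3-[(4S)-2,2-dimethyl-1,3-dioxolan-4-yl]-5-oxooxolan-2-yl]methyl}pent-4-enoic acid F3. Any lactone opened in this step recloses on mild acidification, since O6 is the only free γ-hydroxyl. Activation with isobutyl chloroformate and N-methylmorpholine at −15 °C would give the mixed carbonic anhydride F4, which NaBH4 reduces within minutes at that temperature to 21 while the lactone is inert.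

## Further compounds

F1 | step 5 | (5S)-4-[(1S)-1,2-dihydroxyethyl]-5-(hydroxymethyl)furan-2(5H)-one | O=C1C=C([C@H](O)CO)[C@@H](CO)O1
F2 | step 5 | (5S)-4-[(4S)-2,2-dimethyl-1,3-dioxolan-4-yl]-5-(hydroxymethyl)furan-2(5H)-one | O=C1C=C([C@H]2COC(C)(C)O2)[C@@H](CO)O1
F3 | step 11 | (2R)-2-{[(2R,3S)-3-[(4S)-2,2-dimethyl-1,3-dioxolan-4-yl]-5-oxooxolan-2-yl]methyl}pent-4-enoic acid | O=C1C[C@H]([C@H]2COC(C)(C)O2)[C@@H](C[C@@H](CC=C)C(=O)O)O1
F4 | step 11 | isobutyl carbonic mixed anhydride of F3 | O=C1C[C@H]([C@H]2COC(C)(C)O2)[C@@H](C[C@@H](CC=C)C(=O)OC(=O)OCC(C)C)O1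
F5 | step 17 | C9 triethylsilyl ether of 26 | O=C1[C@@H](COCc2ccccc2)[C@H]([C@H](O)CO[Si](CC)(CC)CC)[C@@H](C[C@@H](CC=C)CO[Si](c2ccccc2)(c2ccccc2)C(C)(C)C)O1
F6 | step 17 | C8 (2R)-2-methylbutanoate of F5 | O=C1[C@@H](COCc2ccccc2)[C@H]([C@H](OC(=O)[C@H](C)CC)CO[Si](CC)(CC)CC)[C@@H](C[C@@H](CC=C)CO[Si](c2ccccc2)(c2ccccc2)C(C)(C)C)O1
F7 | step 17 | C9 aldehyde bearing the C8 (2R)-2-methylbutanoate | O=C1[C@@H](COCc2ccccc2)[C@H]([C@H](OC(=O)[C@H](C)CC)C=O)[C@@H](C[C@@H](CC=C)CO[Si](c2ccccc2)(c2ccccc2)C(C)(C)C)O1
F8 | step 17 | C9=C10 alkylidene phosphonoacetate (E/Z mixture) | O=C1[C@@H](COCc2ccccc2)[C@H]([C@H](OC(=O)[C@H](C)CC)C=C(C(=O)OC)P(=O)(OC)OC)[C@@H](C[C@@H](CC=C)CO[Si](c2ccccc2)(c2ccccc2)C(C)(C)C)O1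
F9 | step 20 | but-3-enyl phosphonate (C1 aldehyde of 34 methylenated; C10 epimers) | O=C1[C@@H](COCc2ccccc2)[C@H]([C@H](OC(=O)[C@H](C)CC)CC(C(=O)OC)P(=O)(OC)OC)[C@@H](C[C@@H](CCC=C)CO[Si](c2ccccc2)(c2ccccc2)C(C)(C)C)O1
F10 | step 20 | 2-substituted methyl acrylate diene (C10=CH2 and C1=CH2) | O=C1[C@@H](COCc2ccccc2)[C@H]([C@H](OC(=O)[C@H](C)CC)CC(=C)C(=O)OC)[C@@H](C[C@@H](CCC=C)CO[Si](c2ccccc2)(c2ccccc2)C(C)(C)C)O1
A1 | alternative 1 | isoxazoline-bridged ten-membered carbocycle (C6=N–O–C8 bridge, C7 tert-butyl acetate arm, C15 TBDPS ether, C14 methyl ester) | N1=C2C[C@H](CO[Si](c3ccccc3)(c3ccccc3)C(C)(C)C)CC/C=C(/C(=O)OC)C[C@@H](O1)[C@H]2CC(=O)OC(C)(C)C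
A2 | alternative 1 | open-chain (E)-aldoxime with (E)-C7=C8 and (E)-C1=C10 alkenes | O/N=C/C[C@H](CO[Si](c1ccccc1)(c1ccccc1)C(C)(C)C)CC/C=C(/C(=O)OC)C/C=C/CC(=O)OC(C)(C)C
A3 | alternative 2 | ten-membered C6 ketone with C8 PMB ether, ring-cis C1=C10 alkene, C14 TBS ether and C15 TBDPS ether | O=C1C[C@H](CO[Si](c2ccccc2)(c2ccccc2)C(C)(C)C)CC/C=C(/CO[Si](C)(C)C(C)(C)C)C[C@@H](OCc2ccc(OC)cc2)C1
A4 | alternative 2 | (1R,2S,5R)-5-(TBDPS-oxymethyl)-2-{3-[tert-butyl(dimethyl)silyl]oxyprop-1-en-2-yl}-1-[(E)-2-(4-methoxybenzyloxy)ethenyl]cyclohexan-1-ol | O[C@]1(/C=C/OCc2ccc(OC)cc2)C[C@H](CO[Si](c2ccccc2)(c2ccccc2)C(C)(C)C)CC[C@H]1C(=C)CO[Si](C)(C)C(C)(C)C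
A5 | alternative 3 | trans,trans lactone with C5 TBDPS ether, C8 dithiane bearing the C9–C10 allyl unit, and C11 dimethylaminomethyl group | O=C1O[C@H](CO[Si](c2ccccc2)(c2ccccc2)C(C)(C)C)[C@@H](C2(CC(=C)COCc3ccc(OC)cc3)SCCCS2)[C@@H]1CN(C)C
A6 | alternative 3 | (5S)-5-(TBDPS-oxymethyl)furan-2(5H)-one | O=C1O[C@H](CO[Si](c2ccccc2)(c2ccccc2)C(C)(C)C)C=C1
A7 | alternative 3 | 2-[2-(4-methoxybenzyloxymethyl)prop-2-en-1-yl]-1,3-dithiane | C=C(COCc1ccc(OC)cc1)CC1SCCCS1
A8 | alternative 3 | dimethylmethyleneammonium iodide | C=[N+](C)C.[I-]
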